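At the reading, 15 min after charging, this flask has to show how far the electrophile has gone and how its unused nucleophile is divided.

common to all: electrophile 0.10 M

|  | nucleophile | solid base | remark | time |
|---|---|---|---|---|
| Tuesday's | 0.060 M | 0.080 M | run made earlier |  |
| Thursday's | 0.090 M | 0.080 M | run made earlier |  |
| flask | 0.120 M | 0.0800 M |  | 15 min |

| run | time / min | electrophile / % | target / % |
|---|---|---|---|
| Tuesday's | 2.00 | 66.2 | 33.3 |
| Tuesday's | 5.00 | 53.4 | 46.4 |
| Tuesday's | 10.0 | 42.6 | 57.2 |
| Tuesday's | 15.0 | 40.3 | 60.0 |
| Thursday's | 1.33 | 60.1 | 41.5 |
| Thursday's | 3.00 | 47.3 | 52.5 |
| Thursday's | 6.00 | 32.9 | 66.6 |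
| Thursday's | 15.0 | 15.8 | 82.7 |

(scatter of a reading: 0.5 percentage points)

* part of the electrophile that has reacted at 15 min
* share of the unused nucleophile that is free and not bound as protonated nucleophile, at 15 min

- given per volume of solution although it is solid: solid base
- at the start none of the solid base is in solution
- the earlier runs do not show how much of nucleophile is bound; that part of a forecast is a guess

The quantity to carry is the equivalent ratio, nucleophile charged per electrophile charged, read as a ceiling on conversion. A ratio of one, the equal charge, is the zero of the scale: below it the ceiling is the ratio, above it full conversion.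

c(nucleophile) / c(electrophile) = 1.20 here; Tuesday's 0.600, Thursday's 0.900

The runs show a ladder. Fastest comes a burst: Tuesday's target at 2.00 min reads 55.5 % of that run's nucleophile charge, Thursday's at 1.33 min reads 46.1 %. Next comes a slower climb, 14 percentage points on Thursday between 3.00 min and 6.00 min. Last comes the approach to the ceiling: Tuesday's target reads 60.0 % at 15.0 min, while Thursday's reads 82.7 %, still below its ratio by 7.3 points.

This flask stands above the zero, so its ceiling is full conversion. Carrying Thursday's gap over gives this reckoning's figure:

c = 92.7 %

The forecast says 96 % reacted and 28 % free, the share called a guess, on the ground that “conversion has no floor short of completion”; its conversion is higher than the reckoning above.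

The simulation gives:

    electrophile + nucleophile → acid set free + target (k = 0.170 /M/s)
    nucleophile + acid set free ⇌ protonated nucleophile, settled at all times (K = 1300 /M)
    acid set free + free base ⇌ salt of the base (K = 1200 /M, k = 0.310 /M/s)
    electrophile + acid set free → side product (k = 0.00500 /M/s)
    acid set free → by-product carried off (k = 0.110 /s)
    solid base ⇌ free base, rate k6*(cs6 - [free base]) while solid is left; crystals form when [free base] > cs6 (solubility = 0.0660 M, k = 0.00610 /s)

The flask reaches 96.1 % reacted, with 77.3 % of its unused nucleophile free. The two part on the share: the forecast put about 0.0065 M free, while the flask holds 0.0186 M free beside 0.00544 M of protonated nucleophile. By 150 min conversion stands at 100 %, with 16.7 % of the nucleophile charge left free, and the ratio leaves 16.7 %. The neighbour charged with 0.048 M of nucleophile has a ratio of 0.480, which makes nucleophile the limiting reagent; it stands at 48.0 % reacted, with 0.17 % of its nucleophile left.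

(All runs were computed from invented constants, and the scatter is random.)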